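Read the table below row by row, and carry one pace out of it.

| flask | solid substrate | reagent | remark | time |
|---|---|---|---|---|
| epsilon | 1.5 M | 1.2 equiv | run made earlier |  |
| flask | 1.0 M | 1.20 equiv |  | 4.0 h |

epsilon run (percent of the solid substrate charged)

| time / min | solid substrate / % | mono adduct / % | double product / % |
|---|---|---|---|
| 6.00 | 93 | 0 | 5 |
| 15.0 | 95 | 3 | 1 |
| 20.0 | 93 | 5 | 1 |
| 30.0 | 87 | 7 | 2 |
| 40.0 | 84 | 10 | 2 |
| 50.0 | 84 | 13 | 3 |

(each reading ± 2 percentage points)

- solid, in amounts per volume of the solution: solid substrate
- what was read earlier has a scatter of 2 percentage points, one standard deviation
- at the start none of the solid substrate is in solution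
- what has only dissolved of solid substrate counts as not reacted
- the reaction counts as stopped when no species that holds the solid substrate changes by six tenths of a point or more over the second half of the time

- the state of affairs at 4.0 h: stopped, and by what, or still going (for what has run out or reacted, a solid counts together with what of it has only dissolved) (the reagent has run out first / all of the solid substrate has reacted / forward and back rates have come level / it is still moving)
- part of the solid substrate that has turned into other species by 4.0 h (what has only dissolved does not count)
- the mono adduct standing at 4.0 h, as a percentage of the solid substrate charged

Start at the last row of the epsilon run. Solid substrate, mono adduct and double product add up to 100% there, but that sum carries the scatter of each reading, so it does not show how much has only dissolved. Set aside the double product of the first row, 5%, since the next row shows 1% and each reading scatters by 2 percentage points.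

Now follow the solid substrate column from 15.0 min to 50.0 min. It falls by 11 points, while the mono adduct column gains 10 points. That gives a pace of 0.00314 min⁻¹ as a fraction of the charge, a reading with the scatter of both ends in it.

Assume that dissolved substrate stands at a steady level while solid lasts, a pseudo-zero-order stretch, so that the fall of the column over these rows is taken as conversion. The rate then follows the reagent, and at equal equivalents the reagent follows the charge, so this fractional pace carries from 1.5 M to 1.0 M.

Invert the pace: 5.30 h is the clearing time, the time a straight line at that pace needs for the whole charge. The new flask is read at 4.0 h, earlier than that, so the line reaches 75.5%. My reckoning is therefore a flask still moving, with conversion under the line as the reagent falls.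

The forecast also says it is still moving: “Solid and reagent both remain”. It puts conversion lower than my line, at 55% (43% to 78%), and mono adduct at 43% (32% to 58%).

The new flask gives it is still moving, conversion 64.2% and mono adduct 40.3%.

    starting material + reagent → mono adduct (k = 0.0247 L mol⁻¹ min⁻¹)
    reagent + mono adduct → double product (k = 4.56 × 10⁻⁴ L mol⁻¹ min⁻¹)
    reagent + double product → tris adduct (k = 0.0206 L mol⁻¹ min⁻¹)
    reagent + double product → over-reaction product (k = 0.0311 L mol⁻¹ min⁻¹)
    mono adduct → side product (k = 0.00359 min⁻¹)
    solid substrate ⇌ starting material, rate k6*(cs6 - [starting material]) while solid is left; crystals form when [starting material] > cs6 (solubility = 0.180 M, k = 0.0691 min⁻¹)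

In this flask, conversion stands 11 points under the line and 9.2 points above the forecast. Now read the same flask at 10 h, twice the clearing time, where the reckoning expects the solid gone. That flask shows solid substrate at 0%, conversion at 95.5% and starting material, the dissolved form, at 4.55%. Its mono adduct has come down from 40.3% at 4.00 h to 23.9%.

(Readings and results were generated by integration with constants of no real substance; the scatter is artificial.)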